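The route rests on disconnecting the O1–C6 bond of the 1,2-dioxane. The quaternary ring carbon C6 carries, besides O1, a methyl group and two methylene arms (C5, C7), so no reagent could choose a face there; its configuration is instead relayed from an enantioselective allylic-alcohol epoxidation. In one operation the hydroperoxide on C3 attacks the tertiary carbon of a C6–C7 oxirane from the back, which closes the six-membered peroxide ring, sets C6 and frees a C7 hydroxyl for chain extension. The cyclisation substrate is a silyl-protected geraniol epoxide bearing the C3 hydroperoxide next to a C2 stereocentre with methyl and vinyl groups; the C9–C10 epoxide is added later by cross-metathesis.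

Key step: step 8

Remarks: Numbering follows the target chain: C1 carboxyl, C2 α-carbon, C3 and C6 ring carbons (O2 on C3, O1 on C6), C7–C8 tether, C9–C10 side-chain epoxide (C10 quaternary). Assumption: (R)-TRIP delivers allyl and crotyl groups to the re face of aldehydes, so the (S)-catalyst is taken for the si-face attack needed in step 4. The carboxylic acid is carried unprotected from step 9 onward, so that no ester has to be cleaved beside the base-sensitive β-peroxy centre.

Step 1
Reactants: 1 geraniol
Product: 2 (2R,3R)-2,3-epoxygeraniol [[(2R,3R)-3-methyl-3-(4-methylpent-3-en-1-yl)oxiran-2-yl]methanol]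
Conditions: Ti(OiPr)4 (cat.), D-(−)-diethyl tartrate (cat.), t-BuOOH, 4 Å MS, CH2Cl2, −20 °C
Reagents that add atoms: tert-butyl hydroperoxide, CC(C)(C)OO
Why: Sharpless asymmetric epoxidation is hydroxyl-directed, so only the allylic alkene reacts, and the D-tartrate catalyst should give the (2R,3R)-epoxide, which sets the future C6 and C7.

Step 2
Reactants: 2 (2R,3R)-2,3-epoxygeraniol
Product: 3 (2R,3R)-2,3-epoxygeranyl TBS ether [tert-butyl{[(2R,3R)-3-methyl-3-(4-methylpent-3-en-1-yl)oxiran-2-yl]methoxy}dimethylsilane]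
Conditions: TBSCl, imidazole, CH2Cl2, 0 °C to rt
Reagents that add atoms: tert-butyldimethylsilyl chloride, CC(C)(C)[Si](C)(C)Cl
Why: Silylation of the primary alcohol gives an ether that cannot act as a neighbouring group toward the oxirane and that withstands ozone, base and mild acid.

Step 3
Reactants: 3 (2R,3R)-2,3-epoxygeranyl TBS ether
Product: 4 3-[(2R,3R)-3-{[(tert-butyldimethylsilyl)oxy]methyl}-2-methyloxiran-2-yl]propanal
Conditions: O3, CH2Cl2, −78 °C; then PPh3, −78 °C to rt
Reagents that add atoms: ozone, [O-][O+]=O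
Why: Ozonolysis with reductive work-up cleaves the only C=C bond to the aldehyde (future C3), and oxirane and silyl ether are inert to ozone and to the phosphine.

Step 4
Reactants: 4 3-[(2R,3R)-3-{[(tert-butyldimethylsilyl)oxy]methyl}-2-methyloxiran-2-yl]propanal; 5 (E)-crotylboronic acid pinacol ester
Product: 7 (3S,4R)-6-[(2R,3R)-3-{[(tert-butyldimethylsilyl)oxy]methyl}-2-methyloxiran-2-yl]-3-methylhex-1-en-4-ol, via pinacol borate ester 6 (not isolated)
Conditions: (S)-TRIP (5 mol %), 4 Å MS, toluene, −30 °C; aq. NaHCO3 work-up; Et3N-deactivated silica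
Reagents that add atoms: none
Why: Chiral phosphoric acid-catalysed asymmetric crotylboration passes through a closed chair transition state, so the (E)-boronate gives the anti product and the (S)-catalyst should direct attack to the si face, which sets C2 (S) and the C3 carbinol (R) under catalyst control because the oxirane centres are too remote to interfere; stereoisomers from imperfect face control become diastereomeric dioxanes and can be removed after step 8.

Step 5
Reactants: 8 2,3-dimethylbut-2-ene
Product: 9 2-methoxyprop-2-yl hydroperoxide (2-hydroperoxy-2-methoxypropane)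
Conditions: O3, CH2Cl2/MeOH, −78 °C; kept and used as a solution
Reagents that add atoms: ozone, [O-][O+]=O; methanol, CO
Why: In the ozonolysis of this symmetrical alkene the carbonyl oxide is trapped by methanol (Criegee solvent trapping) to give the ketal-masked hydroperoxide, with acetone as the only co-product.

Step 6
Reactants: 7 (3S,4R)-6-[(2R,3R)-3-{[(tert-butyldimethylsilyl)oxy]methyl}-2-methyloxiran-2-yl]-3-methylhex-1-en-4-ol; 9 2-methoxyprop-2-yl hydroperoxide
Product: 11 tert-butyl{[(2R,3R)-3-[(3S,4S)-3-[(2-methoxypropan-2-yl)peroxy]-4-methylhex-5-en-1-yl]-3-methyloxiran-2-yl]methoxy}dimethylsilane, via triflate 10 (not isolated)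
Conditions: Tf2O, 2,6-lutidine, CH2Cl2, −78 °C; cold filtration; then 9 (slight excess over base), KOt-Bu, THF, −78 to 0 °C
Reagents that add atoms: none
Why: SN2 alkylation of a peroxide anion by a secondary triflate inverts C3 to the required S configuration; the peroxy anion is an α-effect nucleophile of low basicity, which favours substitution over elimination, and the low temperature limits participation of the oxirane oxygen.

Step 7
Reactants: 11 tert-butyl{[(2R,3R)-3-[(3S,4S)-3-[(2-methoxypropan-2-yl)peroxy]-4-methylhex-5-en-1-yl]-3-methyloxiran-2-yl]methoxy}dimethylsilane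
Product: 12 tert-butyl{[(2R,3R)-3-[(3S,4S)-3-hydroperoxy-4-methylhex-5-en-1-yl]-3-methyloxiran-2-yl]methoxy}dimethylsilane
Conditions: AcOH/THF/H2O, 0 °C to rt, short reaction time
Reagents that add atoms: none
Why: Mild acid hydrolysis of the mixed peroxyketal releases the hydroperoxide faster than aqueous acetic acid attacks the primary silyl ether, and any oxirane opening that starts here already leads toward 13.

Step 8
Reactants: 12 tert-butyl{[(2R,3R)-3-[(3S,4S)-3-hydroperoxy-4-methylhex-5-en-1-yl]-3-methyloxiran-2-yl]methoxy}dimethylsilane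
Product: 13 (1R)-1-[(3S,6S)-6-[(2S)-but-3-en-2-yl]-3-methyl-1,2-dioxan-3-yl]-2-[(tert-butyldimethylsilyl)oxy]ethan-1-ol
Conditions: CSA (10 mol %), CH2Cl2, −20 to 0 °C
Reagents that add atoms: none
Why: The acid activates the oxirane oxygen, the C6–O bond stretches because the tertiary carbon C6 bears positive charge better than C7, and the terminal oxygen of the C3 hydroperoxide attacks C6 anti to the leaving oxygen through a chair-like transition state. The closest known reaction type is the acid-promoted intramolecular opening of epoxides by pendant hydroperoxides, together with the perhydrolysis of trisubstituted epoxides at their tertiary carbon. The 1,2-dioxane closes in the 6-exo-tet mode, with O1–C6 as the only new bond. C6 is the one new stereocentre and is controlled by the substrate, through stereospecific inversion of the epoxide carbon set in step 1, while C7 keeps its oxygen and configuration and C2 and C3 are not touched. The step needs attack at C6 instead of C7 (7-endo) and substitution ahead of full ionisation; the tertiary-versus-secondary difference, the electron-withdrawing silyloxymethyl group on C7 and the non-participating silyl ether favour C6, and a catalytic acid with a weakly nucleophilic counter-ion in a non-polar solvent at low temperature should keep the opening concerted.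

Step 9
Reactants: 13 (1R)-1-[(3S,6S)-6-[(2S)-but-3-en-2-yl]-3-methyl-1,2-dioxan-3-yl]-2-[(tert-butyldimethylsilyl)oxy]ethan-1-ol
Product: 15 (2R)-2-[(3S,6S)-6-{(1R)-2-[(tert-butyldimethylsilyl)oxy]-1-hydroxyethyl}-6-methyl-1,2-dioxan-3-yl]propanoic acid, via aldehyde 14 (not isolated)
Conditions: O3, pyridine, CH2Cl2, −78 °C; then NaClO2, NaH2PO4, 2-methylbut-2-ene, t-BuOH/H2O, 0 °C to rt
Reagents that add atoms: ozone, [O-][O+]=O; sodium chlorite, [Na+].[O-]Cl=O
Why: Pyridine-mediated ozonolysis gives the aldehyde without a reductant that could attack the O–O bond, and immediate Pinnick oxidation in a pH 4 buffer converts the epimerisable β-peroxy aldehyde into the acid before C2 can scramble.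

Step 10
Reactants: 15 (2R)-2-[(3S,6S)-6-{(1R)-2-[(tert-butyldimethylsilyl)oxy]-1-hydroxyethyl}-6-methyl-1,2-dioxan-3-yl]propanoic acid
Product: 16 (2R)-2-[(3S,6S)-6-[(1R)-1,2-dihydroxyethyl]-6-methyl-1,2-dioxan-3-yl]propanoic acid
Conditions: HF·pyridine, pyridine, THF, 0 °C to rt
Reagents that add atoms: none
Why: Fluoride-driven cleavage of the Si–O bond under buffered, weakly acidic conditions avoids the basic fluoride sources that could trigger Kornblum–DeLaMare fragmentation of the peroxide.

Step 11
Reactants: 16 (2R)-2-[(3S,6S)-6-[(1R)-1,2-dihydroxyethyl]-6-methyl-1,2-dioxan-3-yl]propanoic acid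
Product: 17 (2R)-2-[(3S,6S)-6-formyl-6-methyl-1,2-dioxan-3-yl]propanoic acid
Conditions: NaIO4, THF/pH 7 buffer, 0 °C
Reagents that add atoms: none
Why: Periodate glycol cleavage (Malaprade reaction) removes C8 as formaldehyde and leaves C7 as an aldehyde that has no α-hydrogen and so cannot epimerise or eliminate.

Step 12
Reactants: 17 (2R)-2-[(3S,6S)-6-formyl-6-methyl-1,2-dioxan-3-yl]propanoic acid
Product: 18 (2R)-2-[(3S,6S)-6-ethenyl-6-methyl-1,2-dioxan-3-yl]propanoic acid
Conditions: Ph3PCH3Br (3.2 equiv), KHMDS (3 equiv), THF, −78 to 0 °C; pH 4 work-up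
Reagents that add atoms: methyltriphenylphosphonium bromide, C[P+](c1ccccc1)(c1ccccc1)c1ccccc1.[Br-]
Why: In this Wittig methylenation the first equivalent of ylide turns the acid into its carboxylate, which shields C2–H from deprotonation and so from β-elimination of the peroxide, while the remaining ylide converts the aldehyde into the vinyl group.

Step 13
Reactants: 19 dihydro-β-ionone
Product: 20 ethyl (2E)-3-methyl-5-(2,6,6-trimethylcyclohex-1-en-1-yl)pent-2-enoate
Conditions: (EtO)2P(O)CH2CO2Et, NaH, THF, 0 °C to reflux; chromatographic removal of the minor (2Z)-ester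
Reagents that add atoms: triethyl phosphonoacetate, CCOC(=O)CP(=O)(OCC)OCC
Why: Horner–Wadsworth–Emmons olefination of the methyl ketone favours the (E)-enoate under thermodynamic control of the oxaphosphetane, and the minor geometric isomer is separable.

Step 14
Reactants: 20 ethyl (2E)-3-methyl-5-(2,6,6-trimethylcyclohex-1-en-1-yl)pent-2-enoate
Product: 21 (E)-monocyclofarnesol [(2E)-3-methyl-5-(2,6,6-trimethylcyclohex-1-en-1-yl)pent-2-en-1-ol]
Conditions: DIBAL-H, CH2Cl2, −78 °C; Rochelle salt
Reagents that add atoms: none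
Why: DIBAL reduces the enoate in the 1,2-sense to the allylic alcohol without touching either alkene.

Step 15
Reactants: 21 (E)-monocyclofarnesol
Product: 22 [(2S,3S)-3-methyl-3-[2-(2,6,6-trimethylcyclohex-1-en-1-yl)ethyl]oxiran-2-yl]methanol
Conditions: Ti(OiPr)4 (cat.), L-(+)-diethyl tartrate (cat.), t-BuOOH, 4 Å MS, CH2Cl2, −20 °C
Reagents that add atoms: tert-butyl hydroperoxide, CC(C)(C)OO
Why: Sharpless asymmetric epoxidation with the L-tartrate catalyst should give the (2S,3S)-epoxide, which becomes C9 and C10, and the tetrasubstituted ring alkene has no directing hydroxyl and stays intact.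

Step 16
Reactants: 22 [(2S,3S)-3-methyl-3-[2-(2,6,6-trimethylcyclohex-1-en-1-yl)ethyl]oxiran-2-yl]methanol
Product: 24 (2S,3S)-3-ethenyl-2-methyl-2-[2-(2,6,6-trimethylcyclohex-1-en-1-yl)ethyl]oxirane, via epoxy aldehyde 23 (not isolated)
Conditions: Dess–Martin periodinane, NaHCO3, CH2Cl2, 0 °C; filtration; then Ph3PCH3Br, KHMDS, THF, −78 to 0 °C
Reagents that add atoms: methyltriphenylphosphonium bromide, C[P+](c1ccccc1)(c1ccccc1)c1ccccc1.[Br-]
Why: Dess–Martin oxidation followed at once by Wittig methylenation converts the epoxy alcohol into the vinyl epoxide; the sensitive epoxy aldehyde is not stored, and its ring carbon resists enolisation, so the configuration holds.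

Step 17
Reactants: 18 (2R)-2-[(3S,6S)-6-ethenyl-6-methyl-1,2-dioxan-3-yl]propanoic acid; 24 (2S,3S)-3-ethenyl-2-methyl-2-[2-(2,6,6-trimethylcyclohex-1-en-1-yl)ethyl]oxirane (3 equiv)
Product: 25 (2R)-2-[(3S,6S)-6-methyl-6-[(E)-2-{(2S,3S)-3-methyl-3-[2-(2,6,6-trimethylcyclohex-1-en-1-yl)ethyl]oxiran-2-yl}ethenyl]-1,2-dioxan-3-yl]propanoic acid
Conditions: Hoveyda–Grubbs II (10 mol %), CH2Cl2, 40 °C
Reagents that add atoms: none
Why: In this olefin cross-metathesis the quaternary-allylic alkene 18 does not homodimerise and the vinyl epoxide is used in excess, loss of ethene drives the coupling that forms C7=C8, and the ruthenium carbene tolerates dialkyl peroxide, epoxide and free acid and ignores the tetrasubstituted ring alkene.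

Step 18
Reactants: 25 (2R)-2-[(3S,6S)-6-methyl-6-[(E)-2-{(2S,3S)-3-methyl-3-[2-(2,6,6-trimethylcyclohex-1-en-1-yl)ethyl]oxiran-2-yl}ethenyl]-1,2-dioxan-3-yl]propanoic acid
Product: 26 (2R)-2-[(3S,6R)-6-methyl-6-{2-[(2S,3S)-3-methyl-3-[2-(2,6,6-trimethylcyclohex-1-en-1-yl)ethyl]oxiran-2-yl]ethyl}-1,2-dioxan-3-yl]propanoic acid (CNP0204283.1)
Conditions: KO2CN=NCO2K (excess), AcOH (slow addition), CH2Cl2/MeOH, 0 °C to rt
Reagents that add atoms: none
Why: Diimide reduction transfers two hydrogens in a concerted syn fashion to the 1,2-disubstituted alkene and does not touch the O–O bond, the oxirane or the hindered tetrasubstituted alkene, which hydrogenation over a metal would not spare.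

Compound list
1 | geraniol | CC(C)=CCC/C(C)=C/CO | starting material
2 | (2R,3R)-2,3-epoxygeraniol | CC(C)=CCC[C@@]1(C)O[C@@H]1CO | intermediate
3 | (2R,3R)-2,3-epoxygeranyl TBS ether | CC(C)=CCC[C@@]1(C)O[C@@H]1CO[Si](C)(C)C(C)(C)C | intermediate
4 | 3-[(2R,3R)-3-{[(tert-butyldimethylsilyl)oxy]methyl}-2-methyloxiran-2-yl]propanal | O=CCC[C@@]1(C)O[C@@H]1CO[Si](C)(C)C(C)(C)C | intermediate
5 | (E)-crotylboronic acid pinacol ester | C/C=C/CB1OC(C)(C)C(C)(C)O1 | starting material
6 | pinacol borate ester of 7 | C=C[C@H](C)[C@H](OB1OC(C)(C)C(C)(C)O1)CC[C@@]2(C)O[C@@H]2CO[Si](C)(C)C(C)(C)C | intermediate (not isolated)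
7 | (3S,4R)-6-[(2R,3R)-3-{[(tert-butyldimethylsilyl)oxy]methyl}-2-methyloxiran-2-yl]-3-methylhex-1-en-4-ol | C=C[C@H](C)[C@H](O)CC[C@@]1(C)O[C@@H]1CO[Si](C)(C)C(C)(C)C | intermediate
8 | 2,3-dimethylbut-2-ene | CC(C)=C(C)C | starting material
9 | 2-methoxyprop-2-yl hydroperoxide | COC(C)(C)OO | intermediate (reagent made in step 5)
10 | C3 trifluoromethanesulfonate of 7 | C=C[C@H](C)[C@H](OS(=O)(=O)C(F)(F)F)CC[C@@]1(C)O[C@@H]1CO[Si](C)(C)C(C)(C)C | intermediate (not isolated)
11 | tert-butyl{[(2R,3R)-3-[(3S,4S)-3-[(2-methoxypropan-2-yl)peroxy]-4-methylhex-5-en-1-yl]-3-methyloxiran-2-yl]methoxy}dimethylsilane | C=C[C@H](C)[C@@H](OOC(C)(C)OC)CC[C@@]1(C)O[C@@H]1CO[Si](C)(C)C(C)(C)C | intermediate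
12 | tert-butyl{[(2R,3R)-3-[(3S,4S)-3-hydroperoxy-4-methylhex-5-en-1-yl]-3-methyloxiran-2-yl]methoxy}dimethylsilane | C=C[C@H](C)[C@@H](OO)CC[C@@]1(C)O[C@@H]1CO[Si](C)(C)C(C)(C)C | intermediate (key-step precursor)
13 | (1R)-1-[(3S,6S)-6-[(2S)-but-3-en-2-yl]-3-methyl-1,2-dioxan-3-yl]-2-[(tert-butyldimethylsilyl)oxy]ethan-1-ol | CC(C)(C)[Si](C)(C)OC[C@@H](O)[C@]1(C)CC[C@@H]([C@@H](C)C=C)OO1 | intermediate (key-step product)
14 | (2R)-2-[(3S,6S)-6-{(1R)-2-[(tert-butyldimethylsilyl)oxy]-1-hydroxyethyl}-6-methyl-1,2-dioxan-3-yl]propanal | CC(C)(C)[Si](C)(C)OC[C@@H](O)[C@]1(C)CC[C@@H]([C@@H](C)C=O)OO1 | intermediate (not isolated)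
15 | (2R)-2-[(3S,6S)-6-{(1R)-2-[(tert-butyldimethylsilyl)oxy]-1-hydroxyethyl}-6-methyl-1,2-dioxan-3-yl]propanoic acid | CC(C)(C)[Si](C)(C)OC[C@@H](O)[C@]1(C)CC[C@@H]([C@@H](C)C(=O)O)OO1 | intermediate
16 | (2R)-2-[(3S,6S)-6-[(1R)-1,2-dihydroxyethyl]-6-methyl-1,2-dioxan-3-yl]propanoic acid | OC[C@@H](O)[C@]1(C)CC[C@@H]([C@@H](C)C(=O)O)OO1 | intermediate
17 | (2R)-2-[(3S,6S)-6-formyl-6-methyl-1,2-dioxan-3-yl]propanoic acid | O=C[C@]1(C)CC[C@@H]([C@@H](C)C(=O)O)OO1 | intermediate
18 | (2R)-2-[(3S,6S)-6-ethenyl-6-methyl-1,2-dioxan-3-yl]propanoic acid | C=C[C@]1(C)CC[C@@H]([C@@H](C)C(=O)O)OO1 | intermediate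
19 | dihydro-β-ionone | CC(=O)CCC1=C(C)CCCC1(C)C | starting material
20 | ethyl (2E)-3-methyl-5-(2,6,6-trimethylcyclohex-1-en-1-yl)pent-2-enoate | CCOC(=O)/C=C(\C)CCC1=C(C)CCCC1(C)C | intermediate
21 | (E)-monocyclofarnesol | OC/C=C(\C)CCC1=C(C)CCCC1(C)C | intermediate
22 | [(2S,3S)-3-methyl-3-[2-(2,6,6-trimethylcyclohex-1-en-1-yl)ethyl]oxiran-2-yl]methanol | CC1=C(CC[C@]2(C)O[C@H]2CO)C(C)(C)CCC1 | intermediate
23 | (2R,3S)-3-methyl-3-[2-(2,6,6-trimethylcyclohex-1-en-1-yl)ethyl]oxirane-2-carbaldehyde | CC1=C(CC[C@]2(C)O[C@H]2C=O)C(C)(C)CCC1 | intermediate (not isolated)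
24 | (2S,3S)-3-ethenyl-2-methyl-2-[2-(2,6,6-trimethylcyclohex-1-en-1-yl)ethyl]oxirane | CC1=C(CC[C@]2(C)O[C@H]2C=C)C(C)(C)CCC1 | intermediate
25 | (2R)-2-[(3S,6S)-6-methyl-6-[(E)-2-{(2S,3S)-3-methyl-3-[2-(2,6,6-trimethylcyclohex-1-en-1-yl)ethyl]oxiran-2-yl}ethenyl]-1,2-dioxan-3-yl]propanoic acid | CC1=C(CC[C@]2(C)O[C@H]2/C=C/[C@]2(C)CC[C@@H]([C@@H](C)C(=O)O)OO2)C(C)(C)CCC1 | intermediate
26 | (2R)-2-[(3S,6R)-6-methyl-6-{2-[(2S,3S)-3-methyl-3-[2-(2,6,6-trimethylcyclohex-1-en-1-yl)ethyl]oxiran-2-yl]ethyl}-1,2-dioxan-3-yl]propanoic acid | CC1=C(CC[C@]2(C)O[C@H]2CC[C@]2(C)CC[C@@H]([C@@H](C)C(=O)O)OO2)C(C)(C)CCC1 | target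

Total step count: 18. Longest linear sequence: 13 steps (steps 1–4, 6–12, 17 and 18, from geraniol).

Steps most likely to fail

Step 8. The tertiary C6–O bond may ionise before the hydroperoxide has attacked, which would erode the inversion and open paths to hydride shift, elimination or 7-endo closure; the silyl ether may also be lost under the acid. The fallback sets out from 7 and returns at 13, and it forms the ring at the O2–C3 bond under base instead. Alcohol 7 would be mesylated (MsCl, Et3N, CH2Cl2, −20 °C) to the epoxy mesylate F1. Perhydrolysis of its oxirane with ethereal H2O2 and catalytic phosphomolybdic acid, a known opening of trisubstituted epoxides at the tertiary carbon with inversion, should give the hydroperoxy alcohol mesylate F2. KOt-Bu with 18-crown-6 in THF would then close the ring by 6-exo SN2 displacement of the C3 mesylate with inversion, the hydroperoxide being more acidic and more nucleophilic than the C7 hydroxyl, to give 13.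

Step 6. Substitution at the β-branched secondary carbon may lose to E2 elimination toward the conjugated diene, and the oxirane oxygen may take part in the departure of the triflate, or the free epoxy alcohol may cyclise to a tetrahydrofuran during activation. The fallback sets out from 1 and returns at 11, and it installs the peroxide before the oxirane exists. Geraniol 1 would be silylated to geranyl TBS ether F3, and ozonolysis limited to the electron-rich distal alkene (one equivalent of O3, pyridine, −78 °C) would give the aldehyde F4. Crotylboration with 5 and (S)-TRIP as in step 4 would pass through the pinacol borate ester F5 to the anti homoallylic alcohol F6. Its triflate F7 would be displaced by the potassium salt of 9 as in step 6 to give the olefinic perketal F8. Asymmetric epoxidation of the allylic silyl ether alkene with the D-fructose-derived Shi ketone (Oxone, K2CO3, MeCN/dimethoxymethane/aqueous buffer, 0 °C), which should leave the monosubstituted vinyl group and the dialkyl peroxide alone, would then give 11.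

Step 17. Productive metathesis between two hindered alkenes (quaternary allylic carbon on 18, oxirane branch on 24) may be slow, so that self-metathesis of 24 and catalyst decay take over. The fallback sets out from 17 and 21 and returns at 26, replacing metathesis by a Wittig coupling and a late epoxidation. Monocyclofarnesol 21 with Ph3P·HBr would give the allylic phosphonium bromide F9, and KHMDS would convert it into the ylide F10. Wittig reaction of F10 with the potassium salt of 17 would give the diene acid F11, whose C7=C8 geometry is immaterial. Diimide in limited excess should reduce the disubstituted C7=C8 bond ahead of the trisubstituted C9=C10 bond and give the mono-olefin acid F12. Epoxidation with the L-fructose-derived enantiomer of the Shi ketone should then install the (9S,10S)-oxirane faster than the hindered tetrasubstituted ring alkene reacts, to give 26.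

Further compounds
F1 | step 8 | C3 methanesulfonate of 7 (epoxy mesylate) | C=C[C@H](C)[C@H](OS(C)(=O)=O)CC[C@@]1(C)O[C@@H]1CO[Si](C)(C)C(C)(C)C
F2 | step 8 | open-chain hydroperoxy alcohol mesylate (C3 OMs, C6 OOH, C7 OH, C8 OTBS) | C=C[C@H](C)[C@H](OS(C)(=O)=O)CC[C@](C)(OO)[C@H](O)CO[Si](C)(C)C(C)(C)C
F3 | step 6 | geranyl TBS ether | CC(C)=CCC/C(C)=C/CO[Si](C)(C)C(C)(C)C
F4 | step 6 | (4E)-6-[(tert-butyldimethylsilyl)oxy]-4-methylhex-4-enal | O=CCC/C(C)=C/CO[Si](C)(C)C(C)(C)C
F5 | step 6 | pinacol borate ester of F6 | C=C[C@H](C)[C@H](OB1OC(C)(C)C(C)(C)O1)CC/C(C)=C/CO[Si](C)(C)C(C)(C)C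
F6 | step 6 | (3S,4R,7E)-9-[(tert-butyldimethylsilyl)oxy]-3,7-dimethylnona-1,7-dien-4-ol | C=C[C@H](C)[C@H](O)CC/C(C)=C/CO[Si](C)(C)C(C)(C)C
F7 | step 6 | C4 trifluoromethanesulfonate of F6 | C=C[C@H](C)[C@H](OS(=O)(=O)C(F)(F)F)CC/C(C)=C/CO[Si](C)(C)C(C)(C)C
F8 | step 6 | olefinic perketal (C3 2-methoxyprop-2-yl peroxide, C6=C7 alkene) | C=C[C@H](C)[C@@H](OOC(C)(C)OC)CC/C(C)=C/CO[Si](C)(C)C(C)(C)C
F9 | step 17 | [(2E)-3-methyl-5-(2,6,6-trimethylcyclohex-1-en-1-yl)pent-2-en-1-yl]triphenylphosphonium bromide | CC1=C(CC/C(C)=C/C[P+](c2ccccc2)(c2ccccc2)c2ccccc2)C(C)(C)CCC1.[Br-]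
F10 | step 17 | ylide of F9 | CC1=C(CC/C(C)=C/C=P(c2ccccc2)(c2ccccc2)c2ccccc2)C(C)(C)CCC1
F11 | step 17 | diene acid (C7=C8 and (9E)-C9=C10) | CC1=C(CC/C(C)=C/C=C[C@]2(C)CC[C@@H]([C@@H](C)C(=O)O)OO2)C(C)(C)CCC1
F12 | step 17 | mono-olefin acid ((9E)-C9=C10) | CC1=C(CC/C(C)=C/CC[C@]2(C)CC[C@@H]([C@@H](C)C(=O)O)OO2)C(C)(C)CCC1
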